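**Retrosynthetic overview**

- Tetralin numbering: C1 carries the guaiacyl ring, C2 and C3 carry the hydroxymethyl carbons C9 and C10, C4 is the CH2, and ring A runs C4a, C5 (OMe), C6 (OMe), C7 (OH), C8 (H), C8a. The strategy rests on C4 being an unsubstituted CH2 between C3 and the electron-rich ring A carbon C4a (para to the C7 oxygen, ortho to the C5 methoxy), so C4 can be inserted last.
- C10 is disconnected to a C3 ketone (enol triflate towards C4, methoxycarbonylation). The C3 configuration comes from equilibration of the ester while C9 is still a benzyl ether.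
- Ring B is disconnected at C3–C4 and C4–C4a: one carbon from trimethylsilyldiazomethane enlarges the five-membered ring of a trans-2-(benzyloxymethyl)-3-arylindan-1-one, with C4a migrating.
- The indanone comes from trans alkylation at C2 with benzyl chloromethyl ether, after rhodium–BINAP asymmetric hydroacylation of a 2-(1-arylvinyl)benzaldehyde has closed the five-membered ring and set C1.
- The aldehyde comes from methyl 3,5-dihydroxy-4-methoxybenzoate (ring A) and 4-bromo-2-methoxyphenol (guaiacyl ring) by Weinreb ketone synthesis, Wittig methylenation and bromine–lithium exchange/formylation. Ring order: ring A and the guaiacyl ring are bought, the five-membered ring forms in step 9, and it is enlarged to ring B in step 11.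

Key step: step 11

Assumption: which BINAP antipode gives the (3R)-indanone 13 in the rhodium hydroacylation is to be fixed in a trial run; (R)-BINAP is written below as a placeholder for that antipode.

**Route**

Step 1
Reactants: 1 methyl 3,5-dihydroxy-4-methoxybenzoate
Product: 2 methyl 3-(benzyloxy)-5-hydroxy-4-methoxybenzoate
Conditions: BnBr (1.0 equiv), K2CO3 (1.1 equiv), DMF, rt; recovered 1 recycled
Reagents that add atoms: benzyl bromide, BrCc1ccccc1
Why: Williamson etherification of one of two equivalent phenols, so only one mono-ether can form and the statistical mixture (diol, mono-ether, bis-ether) should be separable.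

Step 2
Reactants: 2 methyl 3-(benzyloxy)-5-hydroxy-4-methoxybenzoate
Product: 3 methyl 5-(benzyloxy)-2-bromo-3-hydroxy-4-methoxybenzoate
Conditions: NBS (1.0 equiv), i-Pr2NH (10 mol %), CH2Cl2, 0 °C
Reagents that add atoms: N-bromosuccinimide, O=C1CCC(=O)N1Br
Why: Amine-mediated ortho-selective bromination of a phenol should deliver bromine to the only free position ortho to the hydroxyl (future C4a), the site between OH and the ester-bearing carbon, and not to the position flanked by the bulkier benzyloxy group.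

Step 3
Reactants: 3 methyl 5-(benzyloxy)-2-bromo-3-hydroxy-4-methoxybenzoate
Product: 4 methyl 5-(benzyloxy)-2-bromo-3,4-dimethoxybenzoate
Conditions: MeI, K2CO3, DMF, 40 °C
Reagents that add atoms: iodomethane, CI
Why: Williamson methylation of the remaining phenol fixes the future C5 methoxy group next to the brominated carbon.

Step 4
Reactants: 4 methyl 5-(benzyloxy)-2-bromo-3,4-dimethoxybenzoate
Product: 5 5-(benzyloxy)-2-bromo-N,3,4-trimethoxy-N-methylbenzamide
Conditions: MeNH(OMe)·HCl, i-PrMgCl, THF, −20 → 0 °C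
Reagents that add atoms: N,O-dimethylhydroxylamine hydrochloride, CNOC.Cl
Why: Aminolysis of the ester by the chloromagnesium amide gives the Weinreb amide, and the acid–base consumption of i-PrMgCl should be much faster than bromine–magnesium exchange on this electron-rich bromide.

Step 5
Reactants: 6 4-bromo-2-methoxyphenol
Product: 7 1-(benzyloxy)-4-bromo-2-methoxybenzene
Conditions: BnBr, K2CO3, DMF, rt
Reagents that add atoms: benzyl bromide, BrCc1ccccc1
Why: Williamson benzylation protects the guaiacyl phenol for the organometallic steps.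

Step 6
Reactants: 5 5-(benzyloxy)-2-bromo-N,3,4-trimethoxy-N-methylbenzamide; 7 1-(benzyloxy)-4-bromo-2-methoxybenzene
Product: 9 [5-(benzyloxy)-2-bromo-3,4-dimethoxyphenyl][4-(benzyloxy)-3-methoxyphenyl]methanone, via arylmagnesium bromide 8 (not isolated)
Conditions: 7, Mg, THF, reflux; then 5, THF, 0 °C → rt; aq NH4Cl
Reagents that add atoms: none
Why: Weinreb ketone synthesis, in which the chelated tetrahedral magnesium adduct collapses only on work-up, so the Grignard reagent should add once.

Step 7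
Reactants: 9 [5-(benzyloxy)-2-bromo-3,4-dimethoxyphenyl][4-(benzyloxy)-3-methoxyphenyl]methanone
Product: 10 1-(benzyloxy)-5-{1-[4-(benzyloxy)-3-methoxyphenyl]ethenyl}-4-bromo-2,3-dimethoxybenzene
Conditions: Ph3PCH3Br, KOt-Bu, THF, 0 °C → reflux
Reagents that add atoms: methyltriphenylphosphonium bromide, C[P+](c1ccccc1)(c1ccccc1)c1ccccc1.[Br-]
Why: Wittig methylenation of a non-enolisable diaryl ketone supplies the carbon that becomes C2.

Step 8
Reactants: 10 1-(benzyloxy)-5-{1-[4-(benzyloxy)-3-methoxyphenyl]ethenyl}-4-bromo-2,3-dimethoxybenzene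
Product: 12 4-(benzyloxy)-6-{1-[4-(benzyloxy)-3-methoxyphenyl]ethenyl}-2,3-dimethoxybenzaldehyde, via aryllithium 11 (not isolated)
Conditions: n-BuLi (1.05 equiv), THF, −78 °C; DMF, −78 → 0 °C; aq NH4Cl
Reagents that add atoms: N,N-dimethylformamide, CN(C)C=O
Why: Bromine–lithium exchange at −78 °C should outpace carbolithiation of the electron-rich 1,1-diarylethene, and Bouveault formylation of the aryllithium installs the aldehyde carbon (future C3) on C4a.

Step 9
Reactants: 12 4-(benzyloxy)-6-{1-[4-(benzyloxy)-3-methoxyphenyl]ethenyl}-2,3-dimethoxybenzaldehyde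
Product: 13 (3R)-5-(benzyloxy)-3-[4-(benzyloxy)-3-methoxyphenyl]-6,7-dimethoxy-2,3-dihydro-1H-inden-1-one
Conditions: [Rh(cod)2]BF4 (5 mol %), (R)-BINAP (6 mol %), H2 pre-activation then Ar, acetone, 25–40 °C
Reagents that add atoms: none
Why: Intramolecular rhodium-catalysed asymmetric alkene hydroacylation (aldehyde C–H oxidative addition, hydride delivery to the aryl-bearing alkene carbon, reductive elimination of the five-membered ketone), in which the chiral bisphosphine selects the alkene face and so sets C1; the enantiomeric purity can be raised by crystallisation if needed.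

Step 10
Reactants: 13 (3R)-5-(benzyloxy)-3-[4-(benzyloxy)-3-methoxyphenyl]-6,7-dimethoxy-2,3-dihydro-1H-inden-1-one; 14 benzyl chloromethyl ether
Product: 16 (2R,3R)-5-(benzyloxy)-3-[4-(benzyloxy)-3-methoxyphenyl]-2-[(benzyloxy)methyl]-6,7-dimethoxy-2,3-dihydro-1H-inden-1-one, via lithium enolate 15 (not isolated)
Conditions: LiN(SiMe3)2 (1.05 equiv), THF, −78 °C; 14 (1.3 equiv), −78 → −40 °C; aq NH4Cl
Reagents that add atoms: benzyl chloromethyl ether (14), ClCOCc1ccccc1
Why: Enolate alkylation in which the electrophile should approach the planar indanone enolate anti to the C1 aryl group, giving the trans product that is also the thermodynamically preferred one, and so sets C2.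

Step 11
Reactants: 16 (2R,3R)-5-(benzyloxy)-3-[4-(benzyloxy)-3-methoxyphenyl]-2-[(benzyloxy)methyl]-6,7-dimethoxy-2,3-dihydro-1H-inden-1-one; 17 trimethylsilyldiazomethane
Product: 19 (3R,4R)-6-(benzyloxy)-4-[4-(benzyloxy)-3-methoxyphenyl]-3-[(benzyloxy)methyl]-7,8-dimethoxy-3,4-dihydronaphthalen-2(1H)-one, via silyl ketone 18 (not isolated)
Conditions: 17 (2.0 equiv), BF3·OEt2 (1.5 equiv), CH2Cl2, −78 → −20 °C; then 1 M HCl, THF, 0 °C
Reagents that add atoms: trimethylsilyldiazomethane (17), C[Si](C)(C)C=[N+]=[N-]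
Why: BF3 activates the indanone carbonyl of 16, the diazo carbon of 17 adds to it, and the resulting diazonium alkoxide loses N2 with a 1,2-shift of the ring A carbon C4a to the new carbon (future C4), giving silyl ketone 18, which is protodesilylated on acidic work-up to 19. The closest known reaction type is the Lewis acid-promoted Tiffeneau–Demjanov-type homologation of 1-indanones and other aryl ketones with trimethylsilyldiazomethane, which proceeds with aryl migration. Ring B is not closed by a cyclisation: the existing five-membered ring is enlarged to the six-membered ring by insertion of C4 into the C3–C4a bond, which makes C3–C4 and C4–C4a. No stereocentre is created; C1 is remote from the reacting centre, and C2, although α to the carbonyl, should keep its favoured trans relation to the C1 aryl group because no base is present. The step needs migration of C4a in preference to C2, and the substrate secures this through the C7 benzyloxy group para and the C5 methoxy group ortho to C4a, which raise its migratory aptitude, while C2 is more hindered and deactivated by its β-benzyloxy substituent. The trimethylsilyl group on the inserted carbon should block a second insertion into the more electrophilic product ketone, and the cold, non-basic medium should spare the β-benzyloxy ketone from elimination.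

Step 12
Reactants: 19 (3R,4R)-6-(benzyloxy)-4-[4-(benzyloxy)-3-methoxyphenyl]-3-[(benzyloxy)methyl]-7,8-dimethoxy-3,4-dihydronaphthalen-2(1H)-one
Product: 21 (3R,4R)-6-(benzyloxy)-4-[4-(benzyloxy)-3-methoxyphenyl]-3-[(benzyloxy)methyl]-7,8-dimethoxy-3,4-dihydronaphthalen-2-yl trifluoromethanesulfonate, via potassium enolate 20 (not isolated)
Conditions: KN(SiMe3)2 (1.1 equiv), THF, −78 °C; PhNTf2 (1.2 equiv), −78 → 0 °C
Reagents that add atoms: N-phenylbis(trifluoromethanesulfonimide), O=S(=O)(N(c1ccccc1)S(=O)(=O)C(F)(F)F)C(F)(F)F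
Why: Kinetic deprotonation should occur at the more acidic, less hindered benzylic C4 to give the arene-conjugated enolate, whose O-triflation leaves C2 untouched and so avoids epimerisation and loss of benzyl alkoxide.

Step 13
Reactants: 21 (3R,4R)-6-(benzyloxy)-4-[4-(benzyloxy)-3-methoxyphenyl]-3-[(benzyloxy)methyl]-7,8-dimethoxy-3,4-dihydronaphthalen-2-yl trifluoromethanesulfonate
Product: 22 methyl (3S,4R)-6-(benzyloxy)-4-[4-(benzyloxy)-3-methoxyphenyl]-3-[(benzyloxy)methyl]-7,8-dimethoxy-3,4-dihydronaphthalene-2-carboxylate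
Conditions: Pd(OAc)2 (5 mol %), dppp (6 mol %), CO (1 atm), Et3N, MeOH/DMF, 60 °C
Reagents that add atoms: carbon monoxide, [C-]#[O+]; methanol, CO
Why: Palladium-catalysed methoxycarbonylation of the enol triflate (oxidative addition to zerovalent palladium, CO insertion, methanolysis) installs C10 on C3; the change of descriptor at the benzyloxymethyl-bearing carbon is a priority change only.

Step 14
Reactants: 22 methyl (3S,4R)-6-(benzyloxy)-4-[4-(benzyloxy)-3-methoxyphenyl]-3-[(benzyloxy)methyl]-7,8-dimethoxy-3,4-dihydronaphthalene-2-carboxylate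
Product: 24 methyl (2S,3S,4R)-6-(benzyloxy)-4-[4-(benzyloxy)-3-methoxyphenyl]-3-[(benzyloxy)methyl]-7,8-dimethoxy-1,2,3,4-tetrahydronaphthalene-2-carboxylate, via epimeric ester 23 (not isolated)
Conditions: Mg turnings, MeOH, 0 °C → rt; then NaOMe, MeOH, 60 °C; AcOH quench
Reagents that add atoms: none
Why: Magnesium–methanol conjugate reduction of the β-aryl acrylate leaves the benzyl ethers intact, and methoxide then equilibrates the only epimerisable centre (C3, α to the ester) towards the all-equatorial 2,3-trans ester, the minor cis epimer being resubmitted; the benzyl ether on C9 prevents lactonisation, which would favour the cis ring fusion.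

Step 15
Reactants: 24 methyl (2S,3S,4R)-6-(benzyloxy)-4-[4-(benzyloxy)-3-methoxyphenyl]-3-[(benzyloxy)methyl]-7,8-dimethoxy-1,2,3,4-tetrahydronaphthalene-2-carboxylate
Product: 25 [(2S,3S,4R)-6-(benzyloxy)-4-[4-(benzyloxy)-3-methoxyphenyl]-3-[(benzyloxy)methyl]-7,8-dimethoxy-1,2,3,4-tetrahydronaphthalen-2-yl]methanol
Conditions: LiAlH4, THF, 0 °C → rt; Fieser work-up
Reagents that add atoms: none
Why: Hydride reduction of the ester to the primary alcohol C10 does not touch the stereocentres.

Step 16
Reactants: 25 [(2S,3S,4R)-6-(benzyloxy)-4-[4-(benzyloxy)-3-methoxyphenyl]-3-[(benzyloxy)methyl]-7,8-dimethoxy-1,2,3,4-tetrahydronaphthalen-2-yl]methanol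
Product: 26 (6S,7S,8R)-8-(4-hydroxy-3-methoxyphenyl)-6,7-bis(hydroxymethyl)-3,4-dimethoxy-5,6,7,8-tetrahydronaphthalen-2-ol, the target, (1R,2S,3S) in the tetralin numbering
Conditions: H2 (1 atm), 10% Pd/C, EtOAc/MeOH, rt
Reagents that add atoms: none
Why: Catalytic hydrogenolysis should cleave the two aryl benzyl ethers and the alkyl benzyl ether, while the doubly benzylic C1–H centre carries no heteroatom and is not affected.

**Compound list**

1 | methyl 3,5-dihydroxy-4-methoxybenzoate | COC(=O)c1cc(O)c(OC)c(O)c1 | starting material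
2 | methyl 3-(benzyloxy)-5-hydroxy-4-methoxybenzoate | COC(=O)c1cc(O)c(OC)c(OCc2ccccc2)c1 | intermediate
3 | methyl 5-(benzyloxy)-2-bromo-3-hydroxy-4-methoxybenzoate | COC(=O)c1cc(OCc2ccccc2)c(OC)c(O)c1Br | intermediate
4 | methyl 5-(benzyloxy)-2-bromo-3,4-dimethoxybenzoate | COC(=O)c1cc(OCc2ccccc2)c(OC)c(OC)c1Br | intermediate
5 | 5-(benzyloxy)-2-bromo-N,3,4-trimethoxy-N-methylbenzamide | CON(C)C(=O)c1cc(OCc2ccccc2)c(OC)c(OC)c1Br | intermediate
6 | 4-bromo-2-methoxyphenol | COc1cc(Br)ccc1O | starting material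
7 | 1-(benzyloxy)-4-bromo-2-methoxybenzene | COc1cc(Br)ccc1OCc1ccccc1 | intermediate
8 | [4-(benzyloxy)-3-methoxyphenyl]magnesium bromide | COc1cc([Mg]Br)ccc1OCc1ccccc1 | intermediate
9 | [5-(benzyloxy)-2-bromo-3,4-dimethoxyphenyl][4-(benzyloxy)-3-methoxyphenyl]methanone | COc1cc(C(=O)c2cc(OCc3ccccc3)c(OC)c(OC)c2Br)ccc1OCc1ccccc1 | intermediate
10 | 1-(benzyloxy)-5-{1-[4-(benzyloxy)-3-methoxyphenyl]ethenyl}-4-bromo-2,3-dimethoxybenzene | COc1cc(C(=C)c2cc(OCc3ccccc3)c(OC)c(OC)c2Br)ccc1OCc1ccccc1 | intermediate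
11 | {4-(benzyloxy)-6-{1-[4-(benzyloxy)-3-methoxyphenyl]ethenyl}-2,3-dimethoxyphenyl}lithium | COc1cc(C(=C)c2cc(OCc3ccccc3)c(OC)c(OC)c2[Li])ccc1OCc1ccccc1 | intermediate
12 | 4-(benzyloxy)-6-{1-[4-(benzyloxy)-3-methoxyphenyl]ethenyl}-2,3-dimethoxybenzaldehyde | COc1cc(C(=C)c2cc(OCc3ccccc3)c(OC)c(OC)c2C=O)ccc1OCc1ccccc1 | intermediate
13 | (3R)-5-(benzyloxy)-3-[4-(benzyloxy)-3-methoxyphenyl]-6,7-dimethoxy-2,3-dihydro-1H-inden-1-one | COc1cc([C@@H]2c3cc(OCc4ccccc4)c(OC)c(OC)c3C(=O)C2)ccc1OCc1ccccc1 | intermediate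
14 | benzyl chloromethyl ether | ClCOCc1ccccc1 | starting material
15 | lithium (1R)-6-(benzyloxy)-1-[4-(benzyloxy)-3-methoxyphenyl]-4,5-dimethoxy-1H-inden-3-olate | COc1cc([C@@H]2c3cc(OCc4ccccc4)c(OC)c(OC)c3C(O[Li])=C2)ccc1OCc1ccccc1 | intermediate
16 | (2R,3R)-5-(benzyloxy)-3-[4-(benzyloxy)-3-methoxyphenyl]-2-[(benzyloxy)methyl]-6,7-dimethoxy-2,3-dihydro-1H-inden-1-one | COc1cc([C@@H]2c3cc(OCc4ccccc4)c(OC)c(OC)c3C(=O)[C@H]2COCc2ccccc2)ccc1OCc1ccccc1 | intermediate
17 | trimethylsilyldiazomethane | C[Si](C)(C)C=[N+]=[N-] | starting material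
18 | (3R,4R)-6-(benzyloxy)-4-[4-(benzyloxy)-3-methoxyphenyl]-3-[(benzyloxy)methyl]-7,8-dimethoxy-1-(trimethylsilyl)-3,4-dihydronaphthalen-2(1H)-one (C1 epimers) | COc1cc([C@@H]2c3cc(OCc4ccccc4)c(OC)c(OC)c3C([Si](C)(C)C)C(=O)[C@H]2COCc2ccccc2)ccc1OCc1ccccc1 | intermediate
19 | (3R,4R)-6-(benzyloxy)-4-[4-(benzyloxy)-3-methoxyphenyl]-3-[(benzyloxy)methyl]-7,8-dimethoxy-3,4-dihydronaphthalen-2(1H)-one | COc1cc([C@@H]2c3cc(OCc4ccccc4)c(OC)c(OC)c3CC(=O)[C@H]2COCc2ccccc2)ccc1OCc1ccccc1 | intermediate
20 | potassium (3R,4R)-6-(benzyloxy)-4-[4-(benzyloxy)-3-methoxyphenyl]-3-[(benzyloxy)methyl]-7,8-dimethoxy-3,4-dihydronaphthalen-2-olate | COc1cc([C@@H]2c3cc(OCc4ccccc4)c(OC)c(OC)c3C=C(O[K])[C@H]2COCc2ccccc2)ccc1OCc1ccccc1 | intermediate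
21 | (3R,4R)-6-(benzyloxy)-4-[4-(benzyloxy)-3-methoxyphenyl]-3-[(benzyloxy)methyl]-7,8-dimethoxy-3,4-dihydronaphthalen-2-yl trifluoromethanesulfonate | COc1cc([C@@H]2c3cc(OCc4ccccc4)c(OC)c(OC)c3C=C(OS(=O)(=O)C(F)(F)F)[C@H]2COCc2ccccc2)ccc1OCc1ccccc1 | intermediate
22 | methyl (3S,4R)-6-(benzyloxy)-4-[4-(benzyloxy)-3-methoxyphenyl]-3-[(benzyloxy)methyl]-7,8-dimethoxy-3,4-dihydronaphthalene-2-carboxylate | COc1cc([C@@H]2c3cc(OCc4ccccc4)c(OC)c(OC)c3C=C(C(=O)OC)[C@H]2COCc2ccccc2)ccc1OCc1ccccc1 | intermediate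
23 | methyl (3S,4R)-6-(benzyloxy)-4-[4-(benzyloxy)-3-methoxyphenyl]-3-[(benzyloxy)methyl]-7,8-dimethoxy-1,2,3,4-tetrahydronaphthalene-2-carboxylate (C2 epimers) | COc1cc([C@@H]2c3cc(OCc4ccccc4)c(OC)c(OC)c3CC(C(=O)OC)[C@H]2COCc2ccccc2)ccc1OCc1ccccc1 | intermediate
24 | methyl (2S,3S,4R)-6-(benzyloxy)-4-[4-(benzyloxy)-3-methoxyphenyl]-3-[(benzyloxy)methyl]-7,8-dimethoxy-1,2,3,4-tetrahydronaphthalene-2-carboxylate | COc1cc([C@@H]2c3cc(OCc4ccccc4)c(OC)c(OC)c3C[C@H](C(=O)OC)[C@H]2COCc2ccccc2)ccc1OCc1ccccc1 | intermediate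
25 | [(2S,3S,4R)-6-(benzyloxy)-4-[4-(benzyloxy)-3-methoxyphenyl]-3-[(benzyloxy)methyl]-7,8-dimethoxy-1,2,3,4-tetrahydronaphthalen-2-yl]methanol | COc1cc([C@@H]2c3cc(OCc4ccccc4)c(OC)c(OC)c3C[C@H](CO)[C@H]2COCc2ccccc2)ccc1OCc1ccccc1 | intermediate
26 | (6S,7S,8R)-8-(4-hydroxy-3-methoxyphenyl)-6,7-bis(hydroxymethyl)-3,4-dimethoxy-5,6,7,8-tetrahydronaphthalen-2-ol | COc1cc([C@@H]2c3cc(O)c(OC)c(OC)c3C[C@H](CO)[C@H]2CO)ccc1O | target

**Step count**

Total step count: 16. Longest linear sequence: 15 steps (from 1 to 26 through steps 1–4 and 6–16).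

**Steps most likely to fail**

Step 11 (ring enlargement). The carbonyl is deactivated by the para-benzyloxy and ortho-methoxy donors and screened by the C5 methoxy group and the C2 side chain, so addition of the diazo carbon may be slow. Shift of C2 instead of C4a (giving the regioisomeric 1-tetralone), epoxide formation, or Lewis acid-induced loss of benzyl alcohol from the β-benzyloxy ketone may compete. The fallback keeps the ring enlargement but changes it to an oxidative 1,2-aryl shift. It sets out from 16: non-basic methylenation with Cp2TiMe2 (toluene, 65 °C) should give the exocyclic alkene (1R,2S)-6-(benzyloxy)-1-[4-(benzyloxy)-3-methoxyphenyl]-2-[(benzyloxy)methyl]-4,5-dimethoxy-3-methylidene-2,3-dihydro-1H-indene F1. Treatment of F1 with PhI(OH)OTs in 95% methanol at 0 °C (iodonium formation at the terminal carbon, migration of the electron-rich C4a, hydrolysis of the ketal on work-up) should deliver the ketone, and the route is rejoined at 19.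

Step 2 (bromination). Bromine may enter para to the free hydroxyl, next to the benzyloxy group, or twice, which would misplace the halogen and hence the later formyl group relative to the C5 and C7 oxygens. The fallback omits the halogen and lets the free phenol direct the formyl group. It sets out from 2: amidation (MeNH(OMe)·HCl, i-PrMgCl with one extra equivalent for the phenol) should give 3-(benzyloxy)-5-hydroxy-N,4-dimethoxy-N-methylbenzamide F2. Addition of an excess of Grignard reagent 8 should give [3-(benzyloxy)-5-hydroxy-4-methoxyphenyl][4-(benzyloxy)-3-methoxyphenyl]methanone F3. Wittig methylenation with excess ylide should give 3-(benzyloxy)-5-{1-[4-(benzyloxy)-3-methoxyphenyl]ethenyl}-2-methoxyphenol F4. Magnesium-templated ortho-formylation (MgCl2, Et3N, paraformaldehyde, MeCN, reflux) can only occur at the single free position ortho to the hydroxyl (future C4a) and should give 4-(benzyloxy)-6-{1-[4-(benzyloxy)-3-methoxyphenyl]ethenyl}-2-hydroxy-3-methoxybenzaldehyde F5. Methylation (MeI, K2CO3, DMF) then rejoins the route at 12.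

Step 10 (benzyloxymethylation). The hard chloromethyl ether may alkylate the enolate on oxygen. Proton exchange between product and enolate may lead to double alkylation or E1cB loss of benzyl alkoxide to an exocyclic enone, and the trans selectivity may be incomplete. The fallback replaces the basic enolate alkylation by a Lewis acid-mediated hydroxymethylation followed by acid-catalysed benzylation. It sets out from 13: silylation (Me3SiOTf, Et3N, CH2Cl2, 0 °C) should give {[(1R)-6-(benzyloxy)-1-[4-(benzyloxy)-3-methoxyphenyl]-4,5-dimethoxy-1H-inden-3-yl]oxy}trimethylsilane F6. Mukaiyama aldol reaction with aqueous formaldehyde and Yb(OTf)3 in THF/H2O, with attack anti to the aryl group, should give (2R,3R)-5-(benzyloxy)-3-[4-(benzyloxy)-3-methoxyphenyl]-2-(hydroxymethyl)-6,7-dimethoxy-2,3-dihydro-1H-inden-1-one F7. Benzylation with benzyl 2,2,2-trichloroacetimidate and catalytic TfOH in CH2Cl2 rejoins the route at 16.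

**Further compounds**

F1 | step 11 | (1R,2S)-6-(benzyloxy)-1-[4-(benzyloxy)-3-methoxyphenyl]-2-[(benzyloxy)methyl]-4,5-dimethoxy-3-methylidene-2,3-dihydro-1H-indene | COc1cc([C@@H]2c3cc(OCc4ccccc4)c(OC)c(OC)c3C(=C)[C@H]2COCc2ccccc2)ccc1OCc1ccccc1
F2 | step 2 | 3-(benzyloxy)-5-hydroxy-N,4-dimethoxy-N-methylbenzamide | CON(C)C(=O)c1cc(O)c(OC)c(OCc2ccccc2)c1
F3 | step 2 | [3-(benzyloxy)-5-hydroxy-4-methoxyphenyl][4-(benzyloxy)-3-methoxyphenyl]methanone | COc1cc(C(=O)c2cc(O)c(OC)c(OCc3ccccc3)c2)ccc1OCc1ccccc1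
F4 | step 2 | 3-(benzyloxy)-5-{1-[4-(benzyloxy)-3-methoxyphenyl]ethenyl}-2-methoxyphenol | COc1cc(C(=C)c2cc(O)c(OC)c(OCc3ccccc3)c2)ccc1OCc1ccccc1
F5 | step 2 | 4-(benzyloxy)-6-{1-[4-(benzyloxy)-3-methoxyphenyl]ethenyl}-2-hydroxy-3-methoxybenzaldehyde | COc1cc(C(=C)c2cc(OCc3ccccc3)c(OC)c(O)c2C=O)ccc1OCc1ccccc1
F6 | step 10 | {[(1R)-6-(benzyloxy)-1-[4-(benzyloxy)-3-methoxyphenyl]-4,5-dimethoxy-1H-inden-3-yl]oxy}trimethylsilane | COc1cc([C@@H]2c3cc(OCc4ccccc4)c(OC)c(OC)c3C(O[Si](C)(C)C)=C2)ccc1OCc1ccccc1
F7 | step 10 | (2R,3R)-5-(benzyloxy)-3-[4-(benzyloxy)-3-methoxyphenyl]-2-(hydroxymethyl)-6,7-dimethoxy-2,3-dihydro-1H-inden-1-one | COc1cc([C@@H]2c3cc(OCc4ccccc4)c(OC)c(OC)c3C(=O)[C@H]2CO)ccc1OCc1ccccc1
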